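**Retrosynthetic overview**
1. 9 ⇒ 8 by O-debenzylation. 8 ⇒ 4 + 6 by cutting C5–C6 of the docosanoyl chain between two carbons that are both electrophiles: C5 as a primary bromide, C6 as the decarboxylating carbon of a redox-active stearate. They are joined reductively through an alkyl radical at nickel.
2. Enabling feature: C5 and C6 lie inside the unbranched, heteroatom-free (CH2)20 run C2–C21 of the acyl chain and are stereochemically silent sp3 carbons. C6–C22 is stearic acid minus its carboxyl carbon. C1–C5 is a 5-halopentanoate whose halide sits four CH2 groups from ester carbon C1. The only ring, the 1,4-disubstituted benzene ring with its oxygen, lies beyond the ester and is a spectator.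
3. 4 ⇒ 2 + 5-bromopentanoyl chloride 3 (ester C–O bond); 2 ⇒ 1 (phenol O-benzylation); 6 ⇒ stearic acid 5 + N-hydroxyphthalimide.
4. No ring is formed in the route, since the benzene ring is bought with 1. The target has no stereocentre.

Key step: step 4

**Step 1**
Reactants: 1 3-(4-hydroxyphenyl)propan-1-ol
Product: 2 3-[4-(benzyloxy)phenyl]propan-1-ol
Conditions: BnBr (1.05 equiv), K2CO3 (1.5 equiv), acetone, reflux
Reagents that add atoms: benzyl bromide, BrCc1ccccc1
Why: Williamson ether synthesis in which K2CO3 deprotonates only the phenol (pKa about 10) and not the primary alcohol (pKa about 16), so only the phenoxide should be benzylated and no stereocentre is formed.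

**Step 2**
Reactants: 2 3-[4-(benzyloxy)phenyl]propan-1-ol; 3 5-bromopentanoyl chloride
Product: 4 3-[4-(benzyloxy)phenyl]propyl 5-bromopentanoate
Conditions: pyridine (1.5 equiv), CH2Cl2, 0 °C to rt
Reagents that add atoms: none
Why: Nucleophilic acyl substitution of an acid chloride by a primary alcohol is far faster at 0 °C than any displacement at the primary C–Br bond, and the benzyl aryl ether is inert to pyridine and its hydrochloride.

**Step 3**
Reactants: 5 octadecanoic acid (stearic acid)
Product: 6 1,3-dioxoisoindolin-2-yl octadecanoate (N-hydroxyphthalimide ester of stearic acid)
Conditions: N-hydroxyphthalimide (1.05 equiv), DIC (1.1 equiv), DMAP (5 mol %), CH2Cl2, rt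
Reagents that add atoms: N-hydroxyphthalimide, O=C1c2ccccc2C(=O)N1O
Why: Carbodiimide (Steglich-type) esterification in which DIC activates the acid as its O-acylisourea and the acidic N–OH group intercepts it, which should give the crystalline redox-active ester.

**Step 4**
Reactants: 4 3-[4-(benzyloxy)phenyl]propyl 5-bromopentanoate; 6 1,3-dioxoisoindolin-2-yl octadecanoate
Product: 8 3-[4-(benzyloxy)phenyl]propyl docosanoate, via heptadecyl radical 7 (not isolated)
Conditions: NiBr2·dme (10 mol %), 4,4′,4″-tri-tert-butyl-2,2′:6′,2″-terpyridine (10 mol %), Zn dust (3 equiv), 6 (1.5 equiv, added in portions), DMA–THF, 25–30 °C, argon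
Reagents that add atoms: none
Why: Zn turns the nickel(II) salt into low-valent (terpyridine)nickel, which takes up the primary C–Br bond of 4 by halogen abstraction and rebound as an alkylnickel species; this passes one electron into the phthalimide π system of 6, so that N–O cleavage and loss of CO2 release heptadecyl radical 7, whose capture gives a dialkylnickel(III) centre that makes the C5–C6 bond by reductive elimination before Zn restarts the cycle. The closest known reaction type is the nickel-catalysed reductive C(sp3)–C(sp3) cross-electrophile coupling of N-hydroxyphthalimide esters of primary acids with unactivated primary alkyl bromides, a reductive relative of the mixed Kolbe coupling. No ring is closed and no stereocentre is created. The step needs cross-coupling to win over homocoupling of two primary alkyl partners of like (electrophilic) polarity; this is secured by their different modes of activation (inner-sphere uptake of C–Br against electron transfer to the much more easily reduced N–O ester), by portionwise addition of an excess of the cheap 6 so that 7 stays dilute, and by homodimers (a C34 alkane and a C10 diester) that differ widely in polarity from 8. It also needs chemoselectivity: the alkyl ester and the benzyl aryl ether are not touched by Ni/Zn at room temperature, and because C5 lies four methylenes from C1 neither the radical nor the alkylnickel species is stabilised or able to cyclise onto the ester. The tridentate ligand fills the coordination site that β-hydride elimination would need.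

**Step 5**
Reactants: 8 3-[4-(benzyloxy)phenyl]propyl docosanoate
Product: 9 3-(4-hydroxyphenyl)propyl docosanoate
Conditions: H2 (1 atm), 10 % Pd/C, EtOAc–THF, rt
Reagents that add atoms: none
Why: Catalytic hydrogenolysis cleaves only the benzylic C–O bond of the benzyl aryl ether, because the ester oxygen sits on a non-benzylic 3-arylpropyl carbon and the phenol ring is not reduced at 1 atm of H2.

**Compound list**
1 | 3-(4-hydroxyphenyl)propan-1-ol | OCCCc1ccc(O)cc1 | starting material
2 | 3-[4-(benzyloxy)phenyl]propan-1-ol | OCCCc1ccc(OCc2ccccc2)cc1 | intermediate
3 | 5-bromopentanoyl chloride | O=C(Cl)CCCCBr | starting material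
4 | 3-[4-(benzyloxy)phenyl]propyl 5-bromopentanoate | O=C(CCCCBr)OCCCc1ccc(OCc2ccccc2)cc1 | intermediate
5 | octadecanoic acid (stearic acid) | CCCCCCCCCCCCCCCCCC(=O)O | starting material
6 | 1,3-dioxoisoindolin-2-yl octadecanoate | CCCCCCCCCCCCCCCCCC(=O)ON1C(=O)c2ccccc2C1=O | intermediate
7 | heptadecyl radical (not isolated) | CCCCCCCCCCCCCCCC[CH2] | intermediate
8 | 3-[4-(benzyloxy)phenyl]propyl docosanoate | CCCCCCCCCCCCCCCCCCCCCC(=O)OCCCc1ccc(OCc2ccccc2)cc1 | intermediate
9 | 3-(4-hydroxyphenyl)propyl docosanoate | CCCCCCCCCCCCCCCCCCCCCC(=O)OCCCc1ccc(O)cc1 | target

**Total step count:** 5
**Longest linear sequence:** 4 (steps 1, 2, 4, 5)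

**Steps most likely to fail**

Step 4. Homocoupling of either partner, reduction of the radical or of the alkylnickel species to the alkane, and β-hydride elimination may outrun the cross-coupling.
- The fallback makes the same C5–C6 bond as a C=C bond by olefin metathesis.
- Setting out from 2, acylation with hex-5-enoyl chloride (pyridine, CH2Cl2, 0 °C) should give 3-[4-(benzyloxy)phenyl]propyl hex-5-enoate F1.
- Cross-metathesis of F1 with an excess of octadec-1-ene (second-generation ruthenium alkylidene catalyst, CH2Cl2, 40 °C) should give 3-[4-(benzyloxy)phenyl]propyl (E)-docos-5-enoate F2. Any Z isomer formed beside it converges in the next operation.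
- H2 and Pd/C in EtOAc–THF should then saturate the alkene and cleave the benzyl ether in one operation, and the fallback comes back to the route at 9.

Step 5. The hydrogenolysis may stall through poisoning of the palladium surface by traces of nickel, zinc or halide carried over from step 4, or through poor solubility of the waxy substrate.
- The fallback replaces reduction by Lewis-acid-mediated benzyl cation transfer.
- Setting out from 8, BCl3 with pentamethylbenzene as cation scavenger (CH2Cl2, −78 °C, then aqueous work-up) should free the phenol while the alkyl ester survives at that temperature.
- It comes back to the route at 9. New compounds on this way: none F0.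

Step 2. The chloride set free may exchange with the primary bromide, and pyridine may be quaternised by the alkyl bromide on prolonged contact.
- The fallback activates the alcohol instead of the acid, with no chloride and no amine in the flask.
- Setting out from 2, a Mitsunobu esterification with 5-bromopentanoic acid (PPh3, DIAD, THF, 0 °C to rt) should give the ester directly.
- It comes back to the route at 4. New compounds on this way: none F0.

**Further compounds**
F1 | step 4 | 3-[4-(benzyloxy)phenyl]propyl hex-5-enoate | C=CCCCC(=O)OCCCc1ccc(OCc2ccccc2)cc1
F2 | step 4 | 3-[4-(benzyloxy)phenyl]propyl (E)-docos-5-enoate | CCCCCCCCCCCCCCCC/C=C/CCCC(=O)OCCCc1ccc(OCc2ccccc2)cc1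
F0 | step 5 | none | none
F0 | step 2 | none | none
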